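The earlier runs and the new flask stem from a simulated flask from invented constants; scatter was added.

**Missing material.** Tuesday's run, richer in incoming ligand, has lost more from its balance than Wednesday's: at 20.0 min the gap between the charge and the listed species is 10.1%, larger than the 2.40% of Wednesday's run, so we read a further, ligand-dependent loss of complex with one exchanged.

| flask | starting complex | incoming ligand | remark | time |
|---|---|---|---|---|
| Wednesday's | 0.20 M | 0.13 M | run made earlier |  |
| Tuesday's | 0.20 M | 0.30 M | run made earlier |  |
| flask | 0.20 M | 0.200 M |  | 25 min |

| run | time / min | complex with one exchanged / % | complex with two exchanged / % | starting complex / % |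
|---|---|---|---|---|
| Wednesday's | 3.00 | 14.4 | 0.4 | 86.0 |
| Wednesday's | 6.00 | 23.9 | 0.5 | 75.8 |
| Wednesday's | 8.00 | 28.2 | 0.5 | 71.3 |
| Wednesday's | 12.0 | 35.6 | 0.5 | 63.9 |
| Wednesday's | 15.0 | 38.0 | 0.3 | 59.6 |
| Wednesday's | 20.0 | 41.9 | 0.2 | 55.5 |
| Tuesday's | 3.00 | 29.6 | 0.4 | 70.3 |
| Tuesday's | 6.00 | 45.1 | 0.4 | 52.1 |
| Tuesday's | 8.00 | 52.2 | 0 | 44.2 |
| Tuesday's | 12.0 | 60.3 | 0.4 | 33.3 |
| Tuesday's | 15.0 | 64.7 | 0.2 | 28.3 |
| Tuesday's | 20.0 | 67.0 | 0.7 | 22.2 |

(readings scatter by 0.5 percentage points)

- equivalents of incoming ligand to starting complex, everything else as given, that leave most complex with one exchanged at 25 min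
- the amount of complex with one exchanged then, in percent of the starting complex charged
- the amount of complex with one exchanged with the amounts as given



**Two constants.** We follow one molecule. Wednesday's first reading, with the ligand at its mean over those minutes, gives the first exchange a rate constant kf of about 0.433 L mol⁻¹ min⁻¹. Tuesday's shortfall grows by 4.1 percentage points between 12.0 min and 20.0 min; set against the mean complex with one exchanged, and the ligand counted one per complex converted, this gives an onward constant ko of about 0.0518 L mol⁻¹ min⁻¹. At the ligand charged here, the pseudo-first-order time in which such a molecule has an even chance of reacting on, its onward half-life, is 66.9 min.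

**Two limits.** If no molecule went on, equal charges falling one for one would give 68.4% of complex with one exchanged at 25 min. If those molecules all formed at once and sat at the full charge of ligand, 52.8% would survive. The flask lies between, nearer neither, because its molecules form late and see falling ligand, while the onward half-life is longer than the time. We commit to the middle, 60.6%.

**The forecast.** It gives 59%, a little below ours, and 71% at 1.85 equiv, holding that “the mono product is lost by a further ligand-dependent step”.

    starting complex + incoming ligand ⇌ leaving ligand + complex with one exchanged (K = 13.0, k = 0.00750 L mol⁻¹ s⁻¹)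
    complex with one exchanged + incoming ligand ⇌ leaving ligand + complex with two exchanged (K = 2.90, k = 0.00100 L mol⁻¹ s⁻¹)
    complex with two exchanged + incoming ligand ⇌ leaving ligand + complex with three exchanged (K = 1.70, k = 0.00140 L mol⁻¹ s⁻¹)
    complex with two exchanged → over-reaction product (k = 0.0180 s⁻¹)

**Not at rest.** The flask gives 59.4%, and 69.4% at 1.78 equiv, as forecast; 0.170 M of ligand would move the first by 5 points. With the ligand left at the end and the constant of the second step above, the onward half-life, by that step's forward rate alone, is 199 min in this flask, but 82.9 min in the neighbour charged with 0.34 M, which holds 14.7% of over-reaction product against 5.53% in this flask. Left until 250 min, this flask's ligand falls to 8.43% of its charge, its starting complex moves from 34.8% to 32.6%, over-reaction product reaches 24.1%, and complex with one exchanged drops to 43.2%.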